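The runs stem from a simulated flask for substances that don't exist, noise included.

The question is what doubling the partner, or raising free catalyst to 15 mM, does to the rate at the moment 10% of the starting material is converted.

| flask | starting material | partner | protic impurity | free catalyst | remark |
|---|---|---|---|---|---|
| beta | 0.60 M | 0.30 M | 0.60 M | 0.80 mM | run made earlier |
| gamma | 0.60 M | 0.30 M | 0.60 M | 1.2 mM | run made earlier |
| delta | 0.90 M | 0.30 M | 0.60 M | 1.6 mM | run made earlier |
| flask | 0.60 M | 0.300 M | 0.600 M | 1.6 mM |  |

| run | time / h | product / % | starting material / % |
|---|---|---|---|
| beta | 0.417 | 4 | 94 |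
| beta | 1.33 | 14 | 87 |
| beta | 2.00 | 14 | 84 |
| beta | 3.00 | 18 | 79 |
| beta | 5.00 | 19 | 82 |
| beta | 6.00 | 18 | 80 |
| gamma | 0.500 | 11 | 95 |
| gamma | 0.833 | 12 | 83 |
| gamma | 1.33 | 19 | 83 |
| gamma | 2.00 | 21 | 79 |
| gamma | 4.00 | 28 | 75 |
| gamma | 6.00 | 26 | 79 |
| delta | 0.500 | 8 | 92 |
| delta | 1.50 | 12 | 82 |
| delta | 3.00 | 17 | 81 |
| delta | 4.00 | 18 | 83 |
| delta | 6.00 | 19 | 81 |

(each reading ± 2 percentage points)

- steps thought possible: partner + free catalyst <-> catalyst intermediate A; catalyst intermediate A -> catalyst intermediate B; starting material + catalyst intermediate B <-> catalyst intermediate C; catalyst intermediate C -> catalyst intermediate D; catalyst intermediate D -> free catalyst + product; partner + protic impurity -> quenched reagent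
- no earlier run changes the charge of partner; that part of a forecast is a guess

1. factor on the rate of making product when 10% of the starting material are converted if partner is charged twice over
2. factor on the rate when 10% of the starting material are converted if free catalyst is charged at 15 mM instead

The answer turns on [partner] at that moment, so a ladder of time scales comes first, read from the delta run, which has the flask's catalyst charge. Its first reading gives a rate near 0.144 M h⁻¹. One catalyst turnover then takes about 40.0 s. The flask's mark at 10% comes after about 0.417 h, far later, so the catalyst forms have adjusted to the current [partner] by then. Product in the delta run has nearly levelled by 3.00 h, later again, with starting material still at 81%. Partner is therefore the limiting reagent.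

The delta run ends with this much product from its partner charge, taking the last reading as the end, and I assume the flask's share is the same:

share = 57.0%

The rest of the partner goes to the quench. The quantity to carry is the partner left at the mark, the charge minus the product made divided by that share:

[partner] at the mark = 0.195 M

My own reckoning, with the rate proportional to [partner] and the same partner cost, gives these factors:

doubled charge: 2.54

15 mM, with the quench ignored: 9.38 × 1.23 = 11.6

No run varies the partner, so the first factor is a guess. The forecast says 2.4 and 11: “Possible saturation in partner lowers this, so I take 2.4.”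

The simulation gives 1.56 and 11.1, so the forecast's doubling factor lies 1.54 times too high, while its catalyst factor holds.

    partner + free catalyst ⇌ catalyst intermediate A (K = 10.5 M⁻¹, k = 1050 M⁻¹ h⁻¹)
    catalyst intermediate A → catalyst intermediate B (k = 478 h⁻¹)
    starting material + catalyst intermediate B ⇌ catalyst intermediate C (K = 5.10 M⁻¹, k = 730 M⁻¹ h⁻¹)
    catalyst intermediate C → catalyst intermediate D (k = 17800 h⁻¹)
    catalyst intermediate D → free catalyst + product (k = 9910 h⁻¹)
    partner + protic impurity → quenched reagent (k = 1.51 M⁻¹ h⁻¹)

The doubled flask gains a factor of 1.56, less than the 2.54 reckoned from 0.195 M at the mark with a rate proportional to [partner]. With the catalyst factor of 9.38 divided out, the 15 mM flask gains 1.18, against the reckoned 1.23. The run without the quench shows a part of what the loss of partner does: its rate at the mark is 1.21 times the actual one, and the apparent order at the mark goes from 0.91 to 0.63 in partner and from 1.2 to 1.0 in free catalyst.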